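## Retrosynthetic overview

1. The C11–C12 bond is cut first: an α-sulfonyl carbanion at C11 of the decalin is joined to an ω-silyloxy farnesyl bromide made from farnesyl acetate.
2. Ring B is opened at C8–C9: a samarium ketyl at C8 (methyl ketone) closes 6-exo onto a C9=C11 vinyl sulfone and sets C8 and C9.
3. Ring A is made first, in one step: an enantioselective Diels–Alder reaction of the silyloxy diene C1=C2–C3(OSi)=C4(CH3)2 with (E)-2-methyl-6-oxohept-2-enal (C5=C10, formyl carbon = C9) forms C1–C10 and C4–C5.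
4. Enabling feature: in ring A the C3 oxygen stands 1,4 to the quaternary C10 and next to the gem-dimethyl carbon C4, and C10 carries C9, which can be a formyl group. Ring A is therefore the retron of a 2-silyloxy diene/α-methyl enal cycloaddition, and the trans C5–H/C10–CH3 fusion is stored in the E geometry of the enal.
5. Ring order: ring A (step 5), then ring B (step 7), then chain coupling and unmasking of O3 and the terminal carbinol.

Key step: step 5

Remark: locants follow triterpenoid usage (ring A = C1–C5 and C10, ring B = C5–C10, chain from C11); the sense of induction in step 5 is assigned from the formyl C–H···O model of the catalyst and is not secured by direct precedent on this substrate pair; both catalyst antipodes are available from (R)- or (S)-diphenylprolinol.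

## Route

Step 1
Reactants: 1 isobutyraldehyde (2-methylpropanal); 2 vinylmagnesium bromide
Product: 3 (±)-4-methylpent-1-en-3-ol
Conditions: THF, 0 °C; then H2O
Reagents that add atoms: none
Why: Grignard 1,2-addition of a vinyl nucleophile to an unhindered aldehyde; the carbinol centre forms as a racemate and is erased in step 2.

Step 2
Reactants: 3 (±)-4-methylpent-1-en-3-ol
Product: 4 4-methylpent-1-en-3-one
Conditions: Dess–Martin periodinane, CH2Cl2, 0 °C → rt; distillation
Reagents that add atoms: none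
Why: Dess–Martin oxidation of a secondary allylic alcohol under neutral conditions, which should spare the volatile, polymerisable vinyl ketone.

Step 3
Reactants: 4 4-methylpent-1-en-3-one
Product: 5 tert-butyl(dimethyl)[(4-methylpenta-1,3-dien-3-yl)oxy]silane
Conditions: TBSOTf, Et3N, CH2Cl2, 0 °C → rt
Reagents that add atoms: tert-butyldimethylsilyl trifluoromethanesulfonate, CC(C)(C)[Si](C)(C)OS(=O)(=O)C(F)(F)F
Why: Soft enolisation and O-silylation of a ketone whose only α-hydrogen is the isopropyl methine, so a single 2-silyloxy diene without E/Z isomers should result.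

Step 4
Reactants: 6 6-methylhept-5-en-2-one
Product: 8 (E)-2-methyl-6-oxohept-2-enal, via (E)-7-hydroxy-6-methylhept-5-en-2-one 7 (not isolated)
Conditions: SeO2 (1.1 equiv), 1,4-dioxane/H2O, 80 °C
Reagents that add atoms: selenium dioxide, O=[Se]=O
Why: Riley allylic oxidation (ene reaction, then [2,3]-sigmatropic shift) attacks the (E)-methyl group of the trisubstituted alkene and carries the allylic alcohol on to the (E)-enal.

Step 5
Reactants: 5 tert-butyl(dimethyl)[(4-methylpenta-1,3-dien-3-yl)oxy]silane; 8 (E)-2-methyl-6-oxohept-2-enal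
Product: 9 (1S,6S)-4-{[tert-butyl(dimethyl)silyl]oxy}-1,5,5-trimethyl-6-(3-oxobutyl)cyclohex-3-ene-1-carbaldehyde
Conditions: (3aR)-1-(2-methylphenyl)-3,3-diphenyltetrahydro-1H,3H-pyrrolo[1,2-c][1,3,2]oxazaborole (20 mol%), HN(SO2CF3)2 (18 mol%), 5 (2 equiv), CH2Cl2, −78 → −20 °C; Et3N quench
Reagents that add atoms: none
Why: This is a Lewis-acid-catalysed normal-demand Diels–Alder reaction, concerted but asynchronous: the nucleophilic C4 terminus of the silyl enol ether bonds first to the β-carbon C5 of the boron-bound enal and C1 then closes onto C10. The closest known types are cationic oxazaborolidine-catalysed cycloadditions of 2-silyloxy dienes with α-substituted enals and Lewis-acid-promoted cycloadditions of hindered 2-silyloxy dienes with hindered enals and enones. Ring A is closed as an intermolecular [4+2] cycloaddition, suprafacial on both partners. The relative configuration at C5/C10 (C10–CH3 trans to C5–H, formyl trans to the oxobutyl chain) is transferred from the E geometry of 8; the absolute configuration comes from the catalyst, whose C-phenyl group screens one face of the s-trans enal held by B–O coordination and a formyl C–H···O contact, so that the (3aR)-catalyst is expected to leave the C10 si face open. The regioselectivity needed (C4 to C5, C1 to C10) is secured electronically by the C3 silyloxy group (largest HOMO coefficient at C4, oxygen 1,4 to the formyl-bearing carbon) and sterically, because the C(CH3)2 terminus meets the CH terminus of the dienophile. Only the C5=C10 bond is conjugated to a carbonyl, so the remote methyl ketone should stay untouched, and endo/exo selectivity is irrelevant because neither diene terminus becomes a stereocentre.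

Step 6
Reactants: 9 (1S,6S)-4-{[tert-butyl(dimethyl)silyl]oxy}-1,5,5-trimethyl-6-(3-oxobutyl)cyclohex-3-ene-1-carbaldehyde; 10 diethyl [(phenylsulfonyl)methyl]phosphonate
Product: 11 4-{(1R,6S)-3-{[tert-butyl(dimethyl)silyl]oxy}-2,2,6-trimethyl-6-[(E)-2-(phenylsulfonyl)ethenyl]cyclohex-3-en-1-yl}butan-2-one
Conditions: NaH, THF, 0 °C → rt
Reagents that add atoms: none
Why: Horner–Wadsworth–Emmons olefination with a sulfonyl-stabilised phosphonate anion should be aldehyde-selective over the methyl ketone and E-selective, and the non-enolisable formyl group on quaternary C10 cannot epimerise.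

Step 7
Reactants: 11 4-{(1R,6S)-3-{[tert-butyl(dimethyl)silyl]oxy}-2,2,6-trimethyl-6-[(E)-2-(phenylsulfonyl)ethenyl]cyclohex-3-en-1-yl}butan-2-one
Product: 12 (1R,2R,4aR,8aS)-6-{[tert-butyl(dimethyl)silyl]oxy}-2,5,5,8a-tetramethyl-1-[(phenylsulfonyl)methyl]-1,2,3,4,4a,5,8,8a-octahydronaphthalen-2-ol
Conditions: SmI2 (2.5 equiv), MeOH, THF, −78 → 0 °C
Reagents that add atoms: none
Why: Samarium ketyl–olefin 6-exo-trig radical cyclisation of the C8 ketyl onto the β-carbon C9 of the electron-poor vinyl sulfone should close ring B through a chair with the C9=C11 unit equatorial and the bulky O–Sm group pseudo-equatorial, giving 8α-OH/8β-CH3 and 9α-H, while the trans disposition of the two chains fixed in step 5 imposes the trans ring fusion.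

Step 8
Reactants: 13 (2E,6E)-3,7,11-trimethyldodeca-2,6,10-trien-1-yl acetate (farnesyl acetate)
Product: 14 (2E,6E,10E)-12-hydroxy-3,7,11-trimethyldodeca-2,6,10-trien-1-yl acetate
Conditions: SeO2 (10 mol%), salicylic acid (10 mol%), t-BuOOH, CH2Cl2, rt
Reagents that add atoms: tert-butyl hydroperoxide, CC(C)(C)OO
Why: Catalytic selenium dioxide allylic oxidation is selective for the terminal (E)-methyl group of a polyprenyl chain and gives the (E)-allylic alcohol.

Step 9
Reactants: 14 (2E,6E,10E)-12-hydroxy-3,7,11-trimethyldodeca-2,6,10-trien-1-yl acetate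
Product: 15 (2E,6E,10E)-12-{[tert-butyl(dimethyl)silyl]oxy}-3,7,11-trimethyldodeca-2,6,10-trien-1-yl acetate
Conditions: TBSCl, imidazole, CH2Cl2, rt
Reagents that add atoms: tert-butyldimethylsilyl chloride, CC(C)(C)[Si](C)(C)Cl
Why: Standard silylation of a primary allylic alcohol; the ether is stable to the base of step 12 and is removed by fluoride in step 14.

Step 10
Reactants: 15 (2E,6E,10E)-12-{[tert-butyl(dimethyl)silyl]oxy}-3,7,11-trimethyldodeca-2,6,10-trien-1-yl acetate
Product: 16 (2E,6E,10E)-12-{[tert-butyl(dimethyl)silyl]oxy}-3,7,11-trimethyldodeca-2,6,10-trien-1-ol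
Conditions: K2CO3 (cat.), MeOH, rt
Reagents that add atoms: none
Why: Base-catalysed transesterification (methanolysis) removes the acetate and leaves the silyl ether intact.

Step 11
Reactants: 16 (2E,6E,10E)-12-{[tert-butyl(dimethyl)silyl]oxy}-3,7,11-trimethyldodeca-2,6,10-trien-1-ol
Product: 17 {[(2E,6E,10E)-12-bromo-2,6,10-trimethyldodeca-2,6,10-trien-1-yl]oxy}(tert-butyl)dimethylsilane
Conditions: CBr4, PPh3, CH2Cl2, −20 → 0 °C; used directly
Reagents that add atoms: carbon tetrabromide, BrC(Br)(Br)Br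
Why: Appel bromination of a primary allylic alcohol under neutral, cold conditions proceeds by SN2 without allylic transposition or loss of alkene geometry.

Step 12
Reactants: 12 (1R,2R,4aR,8aS)-6-{[tert-butyl(dimethyl)silyl]oxy}-2,5,5,8a-tetramethyl-1-[(phenylsulfonyl)methyl]-1,2,3,4,4a,5,8,8a-octahydronaphthalen-2-ol; 17 {[(2E,6E,10E)-12-bromo-2,6,10-trimethyldodeca-2,6,10-trien-1-yl]oxy}(tert-butyl)dimethylsilane
Product: 18 (1R,2R,4aR,8aS)-6-{[tert-butyl(dimethyl)silyl]oxy}-1-[(3E,7E,11E)-13-{[tert-butyl(dimethyl)silyl]oxy}-4,8,12-trimethyl-1-(phenylsulfonyl)trideca-3,7,11-trien-1-yl]-2,5,5,8a-tetramethyl-1,2,3,4,4a,5,8,8a-octahydronaphthalen-2-ol (both epimers at the sulfonyl-bearing carbon)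
Conditions: n-BuLi (2.1 equiv), THF/HMPA, −78 °C; then 17, −78 → −20 °C
Reagents that add atoms: none
Why: SN2 alkylation of the α-sulfonyl carbanion (as alkoxide/carbanion dianion) with a primary allylic bromide is the classical sulfone coupling of polyprenoid chains, and the new C11 stereocentre is of no consequence because the sulfonyl group leaves in step 13.

Step 13
Reactants: 18 (alkylated sulfone from step 12)
Product: 19 (1R,2R,4aR,8aS)-6-{[tert-butyl(dimethyl)silyl]oxy}-1-[(3E,7E,11E)-13-{[tert-butyl(dimethyl)silyl]oxy}-4,8,12-trimethyltrideca-3,7,11-trien-1-yl]-2,5,5,8a-tetramethyl-1,2,3,4,4a,5,8,8a-octahydronaphthalen-2-ol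
Conditions: Na(Hg) (5% Na), Na2HPO4, MeOH/THF, −20 °C
Reagents that add atoms: none
Why: Reductive desulfonylation by electron transfer; the sulfone is homoallylic, so no alkene migration is expected, and the buffered medium should keep both silyl groups.

Step 14
Reactants: 19 (bis-silyl compound from step 13)
Product: 20 (4aS,5R,6R,8aR)-6-hydroxy-5-[(3E,7E,11E)-13-hydroxy-4,8,12-trimethyltrideca-3,7,11-trien-1-yl]-1,1,4a,6-tetramethyloctahydronaphthalen-2(1H)-one
Conditions: Bu4NF, AcOH, THF, 0 °C → rt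
Reagents that add atoms: none
Why: Fluoride cleaves the primary silyl ether and the silyl enol ether; the buffered enolate is protonated at C2 (not a stereocentre) to give the C3 ketone.

Step 15
Reactants: 20 (3-oxo compound from step 14)
Product: 21 (2S,4aS,5R,6R,8aR)-5-[(3E,7E,11E)-13-hydroxy-4,8,12-trimethyltrideca-3,7,11-trien-1-yl]-1,1,4a,6-tetramethyldecahydronaphthalene-2,6-diol (target)
Conditions: NaBH4, MeOH/THF, 0 °C
Reagents that add atoms: none
Why: Borohydride reduction of a 4,4-dimethyl-3-ketone in a trans-decalin; hydride should enter from the α face, away from the axial 4β- and 10β-methyl groups, giving the equatorial 3β-alcohol (3S).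

## Compound list

1 | isobutyraldehyde | CC(C)C=O | starting material
2 | vinylmagnesium bromide | C=C[Mg]Br | starting material
3 | (±)-4-methylpent-1-en-3-ol | C=CC(O)C(C)C | intermediate
4 | 4-methylpent-1-en-3-one | C=CC(=O)C(C)C | intermediate
5 | tert-butyl(dimethyl)[(4-methylpenta-1,3-dien-3-yl)oxy]silane | C=CC(O[Si](C)(C)C(C)(C)C)=C(C)C | intermediate
6 | 6-methylhept-5-en-2-one | CC(=O)CCC=C(C)C | starting material
7 | (E)-7-hydroxy-6-methylhept-5-en-2-one | CC(=O)CC/C=C(\C)CO | intermediate (not isolated)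
8 | (E)-2-methyl-6-oxohept-2-enal | O=C/C(C)=C/CCC(C)=O | intermediate
9 | (1S,6S)-4-{[tert-butyl(dimethyl)silyl]oxy}-1,5,5-trimethyl-6-(3-oxobutyl)cyclohex-3-ene-1-carbaldehyde | O=C[C@@]1(C)CC=C(O[Si](C)(C)C(C)(C)C)C(C)(C)[C@@H]1CCC(C)=O | intermediate
10 | diethyl [(phenylsulfonyl)methyl]phosphonate | CCOP(=O)(OCC)CS(=O)(=O)c1ccccc1 | starting material
11 | 4-{(1R,6S)-3-{[tert-butyl(dimethyl)silyl]oxy}-2,2,6-trimethyl-6-[(E)-2-(phenylsulfonyl)ethenyl]cyclohex-3-en-1-yl}butan-2-one | O=S(=O)(/C=C/[C@@]1(C)CC=C(O[Si](C)(C)C(C)(C)C)C(C)(C)[C@@H]1CCC(C)=O)c1ccccc1 | intermediate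
12 | (1R,2R,4aR,8aS)-6-{[tert-butyl(dimethyl)silyl]oxy}-2,5,5,8a-tetramethyl-1-[(phenylsulfonyl)methyl]-1,2,3,4,4a,5,8,8a-octahydronaphthalen-2-ol | O=S(=O)(C[C@@H]1[C@@]2(C)CC=C(O[Si](C)(C)C(C)(C)C)C(C)(C)[C@@H]2CC[C@@]1(C)O)c1ccccc1 | intermediate
13 | (2E,6E)-3,7,11-trimethyldodeca-2,6,10-trien-1-yl acetate | CC(C)=CCC/C(C)=C/CC/C(C)=C/COC(C)=O | starting material
14 | (2E,6E,10E)-12-hydroxy-3,7,11-trimethyldodeca-2,6,10-trien-1-yl acetate | OC/C(C)=C/CC/C(C)=C/CC/C(C)=C/COC(C)=O | intermediate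
15 | (2E,6E,10E)-12-{[tert-butyl(dimethyl)silyl]oxy}-3,7,11-trimethyldodeca-2,6,10-trien-1-yl acetate | CC(C)(C)[Si](C)(C)OC/C(C)=C/CC/C(C)=C/CC/C(C)=C/COC(C)=O | intermediate
16 | (2E,6E,10E)-12-{[tert-butyl(dimethyl)silyl]oxy}-3,7,11-trimethyldodeca-2,6,10-trien-1-ol | CC(C)(C)[Si](C)(C)OC/C(C)=C/CC/C(C)=C/CC/C(C)=C/CO | intermediate
17 | {[(2E,6E,10E)-12-bromo-2,6,10-trimethyldodeca-2,6,10-trien-1-yl]oxy}(tert-butyl)dimethylsilane | CC(C)(C)[Si](C)(C)OC/C(C)=C/CC/C(C)=C/CC/C(C)=C/CBr | intermediate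
18 | (1R,2R,4aR,8aS)-6-{[tert-butyl(dimethyl)silyl]oxy}-1-[(3E,7E,11E)-13-{[tert-butyl(dimethyl)silyl]oxy}-4,8,12-trimethyl-1-(phenylsulfonyl)trideca-3,7,11-trien-1-yl]-2,5,5,8a-tetramethyl-1,2,3,4,4a,5,8,8a-octahydronaphthalen-2-ol (epimers at the sulfonyl carbon) | CC(C)(C)[Si](C)(C)OC/C(C)=C/CC/C(C)=C/CC/C(C)=C/CC(S(=O)(=O)c1ccccc1)[C@@H]1[C@@]2(C)CC=C(O[Si](C)(C)C(C)(C)C)C(C)(C)[C@@H]2CC[C@@]1(C)O | intermediate
19 | (1R,2R,4aR,8aS)-6-{[tert-butyl(dimethyl)silyl]oxy}-1-[(3E,7E,11E)-13-{[tert-butyl(dimethyl)silyl]oxy}-4,8,12-trimethyltrideca-3,7,11-trien-1-yl]-2,5,5,8a-tetramethyl-1,2,3,4,4a,5,8,8a-octahydronaphthalen-2-ol | CC(C)(C)[Si](C)(C)OC/C(C)=C/CC/C(C)=C/CC/C(C)=C/CC[C@@H]1[C@@]2(C)CC=C(O[Si](C)(C)C(C)(C)C)C(C)(C)[C@@H]2CC[C@@]1(C)O | intermediate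
20 | (4aS,5R,6R,8aR)-6-hydroxy-5-[(3E,7E,11E)-13-hydroxy-4,8,12-trimethyltrideca-3,7,11-trien-1-yl]-1,1,4a,6-tetramethyloctahydronaphthalen-2(1H)-one | C/C(=C\CC/C(C)=C/CC/C(C)=C/CC[C@@H]1[C@@]2(C)CCC(=O)C(C)(C)[C@@H]2CC[C@@]1(C)O)CO | intermediate
21 | (2S,4aS,5R,6R,8aR)-5-[(3E,7E,11E)-13-hydroxy-4,8,12-trimethyltrideca-3,7,11-trien-1-yl]-1,1,4a,6-tetramethyldecahydronaphthalene-2,6-diol | C/C(=C\CC/C(C)=C/CC/C(C)=C/CC[C@@H]1[C@@]2(C)CC[C@H](O)C(C)(C)[C@@H]2CC[C@@]1(C)O)CO | target

## Step count and risks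

Total: 15 steps. Longest linear sequence: 10 steps (1, 2, 3, 5, 6, 7, 12, 13, 14, 15).

**Step 5.** The cycloaddition of this doubly hindered pair may be slow. An achiral silyl triflimide pathway or a Mukaiyama aldol 1,2-addition at the formyl group could then compete and lower conversion and enantiomeric purity, and the facial sense could be opposite to the model. Fallback, setting out from 5 and 8 and returning at 12: the two are combined without chiral control under the mixed Lewis acid AlBr3/AlMe3 (toluene/CH2Cl2, about 0 °C), conditions of the type used for hindered 2-silyloxy dienes. This should give 9 together with its enantiomer (1R,6R)-4-{[tert-butyl(dimethyl)silyl]oxy}-1,5,5-trimethyl-6-(3-oxobutyl)cyclohex-3-ene-1-carbaldehyde F1. The racemate is taken through the conditions of steps 6 and 7, which should give, beside 11 and 12, the enantiomers 4-{(1S,6R)-3-{[tert-butyl(dimethyl)silyl]oxy}-2,2,6-trimethyl-6-[(E)-2-(phenylsulfonyl)ethenyl]cyclohex-3-en-1-yl}butan-2-one F2 and (1S,2S,4aS,8aR)-6-{[tert-butyl(dimethyl)silyl]oxy}-2,5,5,8a-tetramethyl-1-[(phenylsulfonyl)methyl]-1,2,3,4,4a,5,8,8a-octahydronaphthalen-2-ol F3. Compound 12 is then separated from F3 by preparative chromatography on a chiral stationary phase.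

**Step 7.** The ketyl may close through the alternative chair with the O–Sm group axial, giving the wrong configuration at C8. Fallback, setting out from 11 and returning at 21: the C8 epimer (1R,2S,4aR,8aS)-6-{[tert-butyl(dimethyl)silyl]oxy}-2,5,5,8a-tetramethyl-1-[(phenylsulfonyl)methyl]-1,2,3,4,4a,5,8,8a-octahydronaphthalen-2-ol F4 is corrected by the elimination/α-face epoxidation/hydride sequence established for this decalin class.
- Bu4NF/AcOH should give (4aS,5R,6S,8aR)-6-hydroxy-1,1,4a,6-tetramethyl-5-[(phenylsulfonyl)methyl]octahydronaphthalen-2(1H)-one F5.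
- Syn-elimination with the Burgess reagent toward the methyl group should give (4aS,5S,8aR)-1,1,4a-trimethyl-6-methylidene-5-[(phenylsulfonyl)methyl]octahydronaphthalen-2(1H)-one F6.
- m-CPBA should attack anti to the axial C10 methyl group and give the 8α,17-epoxide, the spiro-oxirane of F6 with the oxirane oxygen on the α face, F7.
- LiAlH4 should open the oxirane at CH2 and reduce the C3 ketone from the α face, giving (2S,4aS,5R,6R,8aR)-1,1,4a,6-tetramethyl-5-[(phenylsulfonyl)methyl]decahydronaphthalene-2,6-diol F8.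
- Alkylation of its trianion (n-BuLi, 3.2 equiv) with 17 should give (2S,4aS,5R,6R,8aR)-5-[(3E,7E,11E)-13-{[tert-butyl(dimethyl)silyl]oxy}-4,8,12-trimethyl-1-(phenylsulfonyl)trideca-3,7,11-trien-1-yl]-1,1,4a,6-tetramethyldecahydronaphthalene-2,6-diol F9.
- Na(Hg)/Na2HPO4 should give (2S,4aS,5R,6R,8aR)-5-[(3E,7E,11E)-13-{[tert-butyl(dimethyl)silyl]oxy}-4,8,12-trimethyltrideca-3,7,11-trien-1-yl]-1,1,4a,6-tetramethyldecahydronaphthalene-2,6-diol F10, and Bu4NF then gives 21.

**Step 12.** C-alkylation of the hindered dianion, flanked by the C8 alkoxide and quaternary C10, may be sluggish, with proton transfer or elimination of the allylic bromide taking over. Fallback, setting out from 10 and 17 and returning at 18: the C11–C12 bond is made on the unhindered reagent before ring B exists. Alkylation of the sodium salt of 10 with 17 (NaH, THF/DMF) should give diethyl [(3E,7E,11E)-13-{[tert-butyl(dimethyl)silyl]oxy}-4,8,12-trimethyl-1-(phenylsulfonyl)trideca-3,7,11-trien-1-yl]phosphonate F11. Horner–Wadsworth–Emmons reaction of F11 with 9 should give the trisubstituted vinyl sulfone 4-{(1R,6S)-3-{[tert-butyl(dimethyl)silyl]oxy}-6-[(4E,8E,12E)-14-{[tert-butyl(dimethyl)silyl]oxy}-5,9,13-trimethyl-2-(phenylsulfonyl)tetradeca-1,4,8,12-tetraen-1-yl]-2,2,6-trimethylcyclohex-3-en-1-yl}butan-2-one F12, of either C9=C11 geometry. The ketyl cyclisation of step 7 (SmI2, MeOH, THF) then closes ring B and gives 18 directly.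

## Further compounds

F1 | step 5 | (1R,6R)-4-{[tert-butyl(dimethyl)silyl]oxy}-1,5,5-trimethyl-6-(3-oxobutyl)cyclohex-3-ene-1-carbaldehyde | O=C[C@]1(C)CC=C(O[Si](C)(C)C(C)(C)C)C(C)(C)[C@H]1CCC(C)=O
F2 | step 5 | 4-{(1S,6R)-3-{[tert-butyl(dimethyl)silyl]oxy}-2,2,6-trimethyl-6-[(E)-2-(phenylsulfonyl)ethenyl]cyclohex-3-en-1-yl}butan-2-one | O=S(=O)(/C=C/[C@]1(C)CC=C(O[Si](C)(C)C(C)(C)C)C(C)(C)[C@H]1CCC(C)=O)c1ccccc1
F3 | step 5 | (1S,2S,4aS,8aR)-6-{[tert-butyl(dimethyl)silyl]oxy}-2,5,5,8a-tetramethyl-1-[(phenylsulfonyl)methyl]-1,2,3,4,4a,5,8,8a-octahydronaphthalen-2-ol | O=S(=O)(C[C@H]1[C@]2(C)CC=C(O[Si](C)(C)C(C)(C)C)C(C)(C)[C@H]2CC[C@]1(C)O)c1ccccc1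
F4 | step 7 | (1R,2S,4aR,8aS)-6-{[tert-butyl(dimethyl)silyl]oxy}-2,5,5,8a-tetramethyl-1-[(phenylsulfonyl)methyl]-1,2,3,4,4a,5,8,8a-octahydronaphthalen-2-ol | O=S(=O)(C[C@@H]1[C@@]2(C)CC=C(O[Si](C)(C)C(C)(C)C)C(C)(C)[C@@H]2CC[C@]1(C)O)c1ccccc1
F5 | step 7 | (4aS,5R,6S,8aR)-6-hydroxy-1,1,4a,6-tetramethyl-5-[(phenylsulfonyl)methyl]octahydronaphthalen-2(1H)-one | O=S(=O)(C[C@@H]1[C@@]2(C)CCC(=O)C(C)(C)[C@@H]2CC[C@]1(C)O)c1ccccc1
F6 | step 7 | (4aS,5S,8aR)-1,1,4a-trimethyl-6-methylidene-5-[(phenylsulfonyl)methyl]octahydronaphthalen-2(1H)-one | O=S(=O)(C[C@@H]1[C@@]2(C)CCC(=O)C(C)(C)[C@@H]2CCC1=C)c1ccccc1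
F7 | step 7 | 8α,17-epoxide of F6 (spiro-oxirane, oxygen on the face opposite the angular methyl group) | O=S(=O)(C[C@@H]1[C@@]2(C)CCC(=O)C(C)(C)[C@@H]2CC[C@]13CO3)c1ccccc1
F8 | step 7 | (2S,4aS,5R,6R,8aR)-1,1,4a,6-tetramethyl-5-[(phenylsulfonyl)methyl]decahydronaphthalene-2,6-diol | O=S(=O)(C[C@@H]1[C@@]2(C)CC[C@H](O)C(C)(C)[C@@H]2CC[C@@]1(C)O)c1ccccc1
F9 | step 7 | (2S,4aS,5R,6R,8aR)-5-[(3E,7E,11E)-13-{[tert-butyl(dimethyl)silyl]oxy}-4,8,12-trimethyl-1-(phenylsulfonyl)trideca-3,7,11-trien-1-yl]-1,1,4a,6-tetramethyldecahydronaphthalene-2,6-diol | CC(C)(C)[Si](C)(C)OC/C(C)=C/CC/C(C)=C/CC/C(C)=C/CC(S(=O)(=O)c1ccccc1)[C@@H]1[C@@]2(C)CC[C@H](O)C(C)(C)[C@@H]2CC[C@@]1(C)O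
F10 | step 7 | (2S,4aS,5R,6R,8aR)-5-[(3E,7E,11E)-13-{[tert-butyl(dimethyl)silyl]oxy}-4,8,12-trimethyltrideca-3,7,11-trien-1-yl]-1,1,4a,6-tetramethyldecahydronaphthalene-2,6-diol | CC(C)(C)[Si](C)(C)OC/C(C)=C/CC/C(C)=C/CC/C(C)=C/CC[C@@H]1[C@@]2(C)CC[C@H](O)C(C)(C)[C@@H]2CC[C@@]1(C)O
F11 | step 12 | diethyl [(3E,7E,11E)-13-{[tert-butyl(dimethyl)silyl]oxy}-4,8,12-trimethyl-1-(phenylsulfonyl)trideca-3,7,11-trien-1-yl]phosphonate | CCOP(=O)(OCC)C(C/C=C(\C)CC/C=C(\C)CC/C=C(\C)CO[Si](C)(C)C(C)(C)C)S(=O)(=O)c1ccccc1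
F12 | step 12 | 4-{(1R,6S)-3-{[tert-butyl(dimethyl)silyl]oxy}-6-[(4E,8E,12E)-14-{[tert-butyl(dimethyl)silyl]oxy}-5,9,13-trimethyl-2-(phenylsulfonyl)tetradeca-1,4,8,12-tetraen-1-yl]-2,2,6-trimethylcyclohex-3-en-1-yl}butan-2-one | CC(C)(C)[Si](C)(C)OC/C(C)=C/CC/C(C)=C/CC/C(C)=C/CC(=C[C@@]1(C)CC=C(O[Si](C)(C)C(C)(C)C)C(C)(C)[C@@H]1CCC(C)=O)S(=O)(=O)c1ccccc1
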